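## Structural features

The target is a daucane: a cyclopentane (C1–C5) and a cycloheptane (C5–C10 and C1) share the C1–C5 bond. C1 is quaternary (angular methyl), C4 carries isopropyl and a tertiary hydroxyl, C6 carries the 4-hydroxybenzoate, and C8–C9 is a trisubstituted epoxide with the C8 methyl. Calling the face of the C1 methyl the lower face, H5 is also down (cis ring fusion), the C4 hydroxyl and the C6 acyloxy group are both up, and the epoxide oxygen is down. C4, C5 and C6 are therefore a contiguous triad with a 1,3-syn dioxygen pattern anti to H5, next to the quaternary C1. Fragile groups are the epoxide (acid; backside attack by the C4 hydroxyl at C8 is conceivable), the tertiary alcohol once C6 is a ketone (dehydration, retro-aldol), and the aryl ester and free phenol (base). The real difficulty is twofold: the absolute configuration of quaternary C1, and placing H5 on the more alkyl-flanked face between two oxygens on the other face of a flexible seven-membered ring. The key step exploits that C1 carries both the methyl and the allylic C10. The C1–C10 bond is made by a 1,2-shift of C10 from a spiro carbon C5, which turns the six-membered ring C5–C10 of a spiro[4.5]decene into the seven-membered ring.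

## Logic of the disconnections

25 to 24: the phenolic O–Si bond is cut. The phenol is the only acidic hydroxyl and must be masked during acylation and epoxidation. The forward step must spare the ester and the epoxide.

24 to 23: both C–O bonds of the C8–C9 epoxide are cut. The epoxide is the most acid-sensitive group and goes in last, on an alkene that has been a spectator since the key step. The forward step needs lower-face oxygen transfer.

23 to 21 and 22: the C6–O acyl bond is cut, separating the aryl part from the terpenoid core. The forward step must acylate the secondary hydroxyl and leave the tertiary one.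

21 to 20: the C6–H bond is cut. The forward step needs hydride addition from the lower face of a cis-fused ketone.

20 to 17: the C5–H bond is cut and the hydrogen is returned to C6, with C5–O restored as an epoxide bond. This ties the C5 configuration to the epoxide configuration. The forward step needs ionisation of C5–O and not C4–O, with H6 antiperiplanar.

17 to 16: both C–O bonds of the C4–C5 epoxide are cut. The forward step needs oxygen delivery from the C6 hydroxyl, so that C4–O is set by C6.

16 to 15: the C6–H bond is cut. One reagent-controlled stereocentre is enough here, because it is relayed to C4 and C5 in the two following steps.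

15 to 14: the C6=O group is traced to a C4–O bond by allylic transposition. C4 becomes trigonal again, so the C4 configuration of 14 does not matter.

14 to 12: the C4–O bond is cut and the alkene is returned to C4–C5. All oxygen is removed and a C15 hydrocarbon with one stereocentre remains. The forward step needs oxygen at C4 with hydrogen abstraction from C6, and preference for the tetrasubstituted alkene.

12 to 11: the C1–C10 bond is cut and C5–C10 restored. The fused 5-7 system becomes a spiro[4.5]decenol that a cycloaddition can assemble. The forward step needs migration of C10 and not C6, suprafacially, and loss of H4.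

11 to 9 and 10: the C1–CH3 bond is cut. The forward step needs clean 1,2-addition to a hindered, enolisable ketone, preferably anti to the isopropyl group.

9 to 7 and 8: the C5–C10 and C6–C7 bonds are cut. Both rings of the spirocycle then come from a five-carbon diene and an exocyclic enone. The forward step needs para regiochemistry and addition anti to the isopropyl group.

7 to 4: the exocyclic C=C bond is cut to a one-carbon electrophile and a regiodefined enol ether. The forward step must functionalise only the carbon between the carbonyl and the isopropyl-bearing carbon.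

4 to 1 and 2: the C4–isopropyl bond is cut. The forward step needs an enantioselective conjugate addition whose enolate is trapped before it equilibrates.

## Other disconnections considered

Alternative 1: The cut is C1–C5. Forward, Rh2(OAc)4 decomposes methyl (6R)-8-[(tert-butyldimethylsilyl)oxy]-2-diazo-6-methyl-3-oxooctanoate A1, and the carbenoid inserts into the tertiary C–H bond with retention to give methyl 2-{2-[(tert-butyldimethylsilyl)oxy]ethyl}-2-methyl-5-oxocyclopentane-1-carboxylate A2.
- In its favour: the absolute configuration of C1 comes from a chiral-pool stereocentre of a commercial acyclic terpene alcohol and is transferred stereospecifically. On this point it is better than the chosen plan, where C1 depends on a catalytic addition, a facial selection and a migratory preference. The C4 ketone of A2 would take up isopropyl directly as the tertiary carbinol, and C6 is already an oxidised carbon; both are better than the hydrocarbon 12.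
- Against it: A2 holds only the five-membered ring. C7, C8 and its methyl must still be added and the seven-membered ring closed, and C5 is an epimerisable β-keto ester centre.
- Comparison: the two plans are equal in stereospecificity at C1 (retentive insertion against suprafacial shift). The chosen plan builds the full C15 skeleton in five steps but then pays six steps of oxidation. The alternative would pay in ring construction, so the overall length should be similar or longer.

Alternative 2: The cuts are C1–C5 and C1–C10. Forward, [Cu(MeCN)4]PF6 with a chiral bis(oxazoline) converts 3-diazo-1-[2-(2-methoxy-4-methylphenyl)-1,3-dioxolan-2-yl]butan-2-one A3 into a carbenoid that adds to the arene, and the norcaradiene opens to the methoxy-substituted 8a-methyl azulenone ketal A4.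
- In its favour: both rings, quaternary C1 and the C8 methyl arise in one catalytic asymmetric step, and oxygen is already at C4 and C6. In ring construction and oxidation pattern it is better than the chosen plan.
- Against it: enantiocontrol in forming a quaternary centre from a methyl-substituted carbenoid is substrate-dependent. The carbenoid must choose the unsubstituted ortho bond. The C2 carbonyl is surplus. The triene has no C8–C9 alkene, so it must be reduced and isomerised position-selectively. The isopropyl group is still missing.
- Comparison: mechanistically both plans create C1–C10 in the key step. Here the later redox and alkene-position corrections would probably cancel the early gain, whereas the chosen plan carries the C8–C9 alkene untouched from the cycloaddition.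

Alternative 3: The cuts are C5–C6 and O–C4. Forward, NaOCl oxidises (Z)-3-methyl-5-[(1S)-1-methyl-3-(propan-2-yl)cyclopent-2-en-1-yl]pent-3-enal oxime A5, and the dipole adds across the cyclopentene to give the tricyclic isoxazoline A6.
- In its favour: the tether from C1 forces addition to the upper face, so C4–O up and H5 down are set in one step. N–O cleavage (Mo(CO)6) would give 20 directly. In stereocontrol at C4 and C5 it is better than the chosen plan, which needs the three-step relay of steps 8 to 10. The two plans are equal in carrying the C8–C9 alkene through.
- Against it: A5 needs an enantioenriched quaternary centre and a Z-trisubstituted alkene, neither of which is cheap. Closing a seven-membered ring onto a trisubstituted dipolarophile with oxygen attacking the fully substituted carbon must compete with dipole dimerisation.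
- Comparison: the alternative is stronger after ring closure and weaker before it. The chosen plan reaches the complete skeleton from four simple materials in five steps.

Key step: step 5

Remarks:
- Atoms are numbered C1 (methyl-bearing fusion carbon) to C5 round the five-membered ring and C6 to C10 round the seven-membered ring; "lower face" is the face of the C1 methyl.
- The structures of 11 and 12 were checked against each other and against the target and need no correction: C10 trans to isopropyl at the spiro centre of 11 leads to (1S)-12. The spiro name of 11 (dec-7-ene) and the numbering used here (C8=C9) describe the same alkene.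
- Design changes: the nucleophile in step 1 is a dialkylzinc, since branched Grignard reagents tend to give poorer enantioselection with the usual copper–diphosphine catalysts; the oxidation phase (steps 6 to 11) runs through an enone so that C4, C5 and C6 are set by reagent control and relay and not by the facial bias of 12; and 11 is used as the C1 epimer whose C1–O bond is antiperiplanar to C5–C10.
- Assumptions: 22 is purchased; the ligand antipode in step 1 is the one that gives the (S) enolate.

## Steps

Step 1
Reactants: 1 cyclopent-2-en-1-one; 2 diisopropylzinc
Product: 4 (S)-trimethyl{[3-(propan-2-yl)cyclopent-1-en-1-yl]oxy}silane, via isopropylzinc enolate 3 (not isolated)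
Conditions: (CuOTf)2·C6H6 (1 mol %), chiral dipeptide 2-(diphenylphosphino)benzaldimine ligand (2.4 mol %), toluene, −30 °C; then Me3SiOTf, Et3N, −30 to 0 °C
Reagents that add atoms: diisopropylzinc (2), CC(C)[Zn]C(C)C; trimethylsilyl trifluoromethanesulfonate, C[Si](C)(C)OS(=O)(=O)C(F)(F)F
Why: Copper-catalysed enantioselective conjugate addition of a dialkylzinc to a cyclic enone sets the isopropyl-bearing centre by catalyst control. Silylation of the zinc enolate fixes the enolate regiochemistry for step 2.

Step 2
Reactants: 4 (S)-trimethyl{[3-(propan-2-yl)cyclopent-1-en-1-yl]oxy}silane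
Product: 7 (S)-2-methylidene-3-(propan-2-yl)cyclopentan-1-one, via Mannich base 5 (not isolated), via quaternary ammonium iodide 6 (not isolated)
Conditions: H2C=NMe2+ I−, CH2Cl2, 20 °C; aq NaHCO3; MeI, Et2O; aq NaHCO3/CH2Cl2, 20 °C; used at once
Reagents that add atoms: dimethylmethyleneammonium iodide, C=[N+](C)C.[I-]
Why: Mannich reaction of a silyl enol ether with a preformed iminium salt occurs only at the enol carbon. Quaternisation and Hofmann-type β-elimination then unveil the exocyclic enone without touching the stereocentre.

Step 3
Reactants: 7 (S)-2-methylidene-3-(propan-2-yl)cyclopentan-1-one; 8 isoprene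
Product: 9 (4S,5S)-8-methyl-4-(propan-2-yl)spiro[4.5]dec-7-en-1-one
Conditions: isoprene (5 equiv), EtAlCl2 (0.3 equiv), CH2Cl2, −78 to −30 °C
Reagents that add atoms: isoprene (8), C=CC(C)=C
Why: Lewis-acid-catalysed Diels–Alder reaction. The diene methyl ends para to the spiro carbon, and the diene adds to the alkene face anti to the adjacent isopropyl group, which sets the spiro centre with C10 trans to isopropyl.

Step 4
Reactants: 9 (4S,5S)-8-methyl-4-(propan-2-yl)spiro[4.5]dec-7-en-1-one; 10 methyllithium
Product: 11 (1S,4S,5S)-1,8-dimethyl-4-(propan-2-yl)spiro[4.5]dec-7-en-1-ol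
Conditions: CeCl3 (anhydrous), THF, −78 °C; aq NH4Cl
Reagents that add atoms: methyllithium (10), [Li]C
Why: Organocerium 1,2-addition to a hindered, enolisable ketone. Attack anti to the isopropyl group, on the side of the allylic arm C10, should give mainly the epimer with hydroxyl trans to C10; the minor epimer ionises to the same cation.

Step 5
Reactants: 11 (1S,4S,5S)-1,8-dimethyl-4-(propan-2-yl)spiro[4.5]dec-7-en-1-ol
Product: 12 (S)-dauca-4,8-diene [(8aS)-6,8a-dimethyl-3-(propan-2-yl)-1,2,4,5,8,8a-hexahydroazulene]
Conditions: BF3·OEt2 (0.5 equiv), CH2Cl2, −78 to −20 °C; Et3N, aq NaHCO3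
Reagents that add atoms: none
Why: Wagner–Meerwein 1,2-alkyl shift with ring expansion: BF3 coordinates the tertiary hydroxyl, C1–O ionises, and the C5–C10 σ bond migrates to C1. That bond is the better donor because it is allylic, and in (1S)-11 it is antiperiplanar to the leaving group. The shift is suprafacial with retention at C10, so C10 arrives on the cyclopentane face it occupied at C5; this fixes the one new stereocentre, C1, as S, and the controlling element is the spiro centre set in step 3. The seven-membered ring is not closed by a cyclisation but by one-carbon expansion of the six-membered ring (C1 is inserted between C5 and C10), and the cyclopentane becomes the fused five-membered ring. The tertiary cation at C5 loses H4 to give the tetrasubstituted alkene. Dienes formed by proton loss from the C1 cation, or the C5–C6 alkene isomer, can re-enter the cation manifold and should drain to 12. The closest known reaction type is the acid-promoted ring expansion of spiro tertiary carbinols, the acorane-to-daucane direction presumed in biosynthesis. The step needs migration of C10 and not C6 (a C6 shift would give the C7–C8 alkene isomer with the opposite C1 configuration) and no protonation of the C8–C9 alkene, which low temperature, substoichiometric Lewis acid and a basic quench should secure.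

Step 6
Reactants: 12 (S)-dauca-4,8-diene
Product: 14 (1S)-dauca-5,8-dien-4-ol (both C4 epimers), via allylic hydroperoxide 13 (not isolated)
Conditions: O2, tetraphenylporphyrin (cat.), visible light, CH2Cl2, −20 °C; then PPh3, 0 °C
Reagents that add atoms: dioxygen, O=O
Why: Schenck ene reaction of singlet oxygen, faster at the tetrasubstituted than at the trisubstituted alkene. Oxygen should bond to C4, remote from quaternary C1, with hydrogen taken from C6 (C1 has none and the isopropyl methine is unreactive); the C4 configuration is irrelevant because step 7 makes C4 trigonal again.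

Step 7
Reactants: 14 (1S)-dauca-5,8-dien-4-ol (both C4 epimers)
Product: 15 (S)-dauca-4,8-dien-6-one
Conditions: [C5H5NH][CrO3Cl] (pyridinium chlorochromate), NaOAc, 4 Å sieves, CH2Cl2, 20 °C
Reagents that add atoms: none
Why: Babler–Dauben oxidative 1,3-transposition of a tertiary allylic alcohol: chromate ester, [3,3] shift of the ester to C6, then oxidation to the conjugated enone. Both C4 epimers converge.

Step 8
Reactants: 15 (S)-dauca-4,8-dien-6-one
Product: 16 (1S,6R)-dauca-4,8-dien-6-ol
Conditions: (S)-2-methyl-CBS-oxazaborolidine (0.2 equiv), catecholborane, toluene, −78 °C; aq NaOH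
Reagents that add atoms: none
Why: Corey–Bakshi–Shibata reduction: the fully substituted alkenyl carbon C5 is the large group and C7H2 the small one, so the (S) catalyst should give the (6R) alcohol whatever the remote C1 centre. Any minor-enantiomer 15 becomes a separable diastereomer here.

Step 9
Reactants: 16 (1S,6R)-dauca-4,8-dien-6-ol
Product: 17 (1S,4R,5S,6R)-4,5-epoxydauc-8-en-6-ol
Conditions: VO(acac)2 (5 mol %), tBuOOH, toluene, 0 to 20 °C
Reagents that add atoms: tert-butyl hydroperoxide, CC(C)(C)OO
Why: Hydroxyl-directed vanadium-catalysed epoxidation: A(1,3) strain with the isopropyl group keeps H6 in the alkene plane and the C6 oxygen over the upper face, so oxygen is delivered there and C4–O is set up. The allylic alkene should react well before the homoallylic C8–C9 alkene.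

Step 10
Reactants: 17 (1S,4R,5S,6R)-4,5-epoxydauc-8-en-6-ol
Product: 20 (1S,4R,5R)-4-hydroxydauc-8-en-6-one, via epoxy trimethylsilyl ether 18 (not isolated), via 4-trimethylsilyloxy ketone 19 (not isolated)
Conditions: Me3SiOTf (2.5 equiv), 2,6-lutidine, CH2Cl2, −78 °C; then MeOH, citric acid, 0 °C
Reagents that add atoms: none
Why: Semipinacol rearrangement of a 2,3-epoxy silyl ether (non-aldol aldol type): the silyl triflate activates the epoxide and H6, antiperiplanar to C5–O in the syn epoxy alcohol, shifts to C5 with inversion as C6 becomes the carbonyl. This puts H5 down and leaves C4–O up; mild methanolysis removes the tertiary silyl ether.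

Step 11
Reactants: 20 (1S,4R,5R)-4-hydroxydauc-8-en-6-one
Product: 21 (1S,4R,5S,6R)-dauc-8-ene-4,6-diol
Conditions: NaBH4, MeOH, −40 °C
Reagents that add atoms: none
Why: Hydride reduction of a ketone in a cis-fused bicycle: the hydride should attack C6 from the open lower face, anti to the five-membered ring and its C4 substituents. This gives the upper (6R) alcohol syn to the C4 hydroxyl.

Step 12
Reactants: 21 (1S,4R,5S,6R)-dauc-8-ene-4,6-diol; 22 4-[(tert-butyldimethylsilyl)oxy]benzoic acid
Product: 23 (1S,4R,5S,6R)-4-hydroxydauc-8-en-6-yl 4-[(tert-butyldimethylsilyl)oxy]benzoate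
Conditions: EDC·HCl, DMAP (cat.), CH2Cl2, 20 °C
Reagents that add atoms: 4-[(tert-butyldimethylsilyl)oxy]benzoic acid (22), CC(C)(C)[Si](C)(C)Oc1ccc(cc1)C(O)=O
Why: Steglich-type carbodiimide esterification: only the secondary C6 hydroxyl should react, the tertiary C4 hydroxyl being inert under these conditions. The phenol is masked so that the acid cannot self-condense.

Step 13
Reactants: 23 (1S,4R,5S,6R)-4-hydroxydauc-8-en-6-yl 4-[(tert-butyldimethylsilyl)oxy]benzoate
Product: 24 (1S,4R,5S,6R,8R,9S)-8,9-epoxy-4-hydroxydaucan-6-yl 4-[(tert-butyldimethylsilyl)oxy]benzoate
Conditions: mCPBA, NaHCO3, CH2Cl2, 0 °C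
Reagents that add atoms: 3-chloroperoxybenzoic acid, OOC(=O)c1cccc(Cl)c1
Why: Prilezhaev epoxidation of the only remaining alkene: the peracid should approach the lower face of the seven-membered ring, away from the five-membered ring and the C6 ester on the upper face. The bicarbonate buffer protects the acid-sensitive product.

Step 14
Reactants: 24 (1S,4R,5S,6R,8R,9S)-8,9-epoxy-4-hydroxydaucan-6-yl 4-[(tert-butyldimethylsilyl)oxy]benzoate
Product: 25 (1S,4R,5S,6R,8R,9S)-8,9-epoxy-4-hydroxydaucan-6-yl 4-hydroxybenzoate (target)
Conditions: Bu4NF, AcOH, THF, 0 °C
Reagents that add atoms: none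
Why: Fluoride cleavage of an aryl silyl ether, which under acetic acid buffering should be much faster than any reaction of the ester or the epoxide.

## Compound list

1 | cyclopent-2-en-1-one | O=C1C=CCC1 | starting material
2 | diisopropylzinc | CC(C)[Zn]C(C)C | starting material
3 | isopropylzinc (S)-3-(propan-2-yl)cyclopent-1-en-1-olate | CC(C)[Zn]OC1=C[C@H](C(C)C)CC1 | intermediate (not isolated)
4 | (S)-trimethyl{[3-(propan-2-yl)cyclopent-1-en-1-yl]oxy}silane | C[Si](C)(C)OC1=C[C@H](C(C)C)CC1 | intermediate
5 | (2R,3S)-2-[(dimethylamino)methyl]-3-(propan-2-yl)cyclopentan-1-one | CN(C)C[C@@H]1C(=O)CC[C@H]1C(C)C | intermediate (not isolated)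
6 | N-methyl quaternary ammonium iodide of 5 (same configuration) | C[N+](C)(C)C[C@@H]1C(=O)CC[C@H]1C(C)C.[I-] | intermediate (not isolated)
7 | (S)-2-methylidene-3-(propan-2-yl)cyclopentan-1-one | C=C1C(=O)CC[C@H]1C(C)C | intermediate
8 | isoprene | C=CC(C)=C | starting material
9 | (4S,5S)-8-methyl-4-(propan-2-yl)spiro[4.5]dec-7-en-1-one | CC(C)[C@@H]1CCC(=O)[C@]12CCC(C)=CC2 | intermediate
10 | methyllithium | [Li]C | starting material
11 | (1S,4S,5S)-1,8-dimethyl-4-(propan-2-yl)spiro[4.5]dec-7-en-1-ol | CC(C)[C@@H]1CC[C@](C)(O)[C@]12CCC(C)=CC2 | intermediate (key-step precursor)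
12 | (S)-dauca-4,8-diene | CC(C)C1=C2CCC(C)=CC[C@]2(C)CC1 | intermediate (key-step product)
13 | (1S)-4-hydroperoxydauca-5,8-diene (both C4 epimers) | CC(C)C1(OO)CC[C@@]2(C)CC=C(C)CC=C12 | intermediate (not isolated)
14 | (1S)-dauca-5,8-dien-4-ol (both C4 epimers) | CC(C)C1(O)CC[C@@]2(C)CC=C(C)CC=C12 | intermediate
15 | (S)-dauca-4,8-dien-6-one | CC(C)C1=C2C(=O)CC(C)=CC[C@]2(C)CC1 | intermediate
16 | (1S,6R)-dauca-4,8-dien-6-ol | CC(C)C1=C2[C@H](O)CC(C)=CC[C@]2(C)CC1 | intermediate
17 | (1S,4R,5S,6R)-4,5-epoxydauc-8-en-6-ol | CC(C)[C@@]12O[C@@]13[C@H](O)CC(C)=CC[C@]3(C)CC2 | intermediate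
18 | trimethylsilyl ether of 17 | CC(C)[C@@]12O[C@@]13[C@H](O[Si](C)(C)C)CC(C)=CC[C@]3(C)CC2 | intermediate (not isolated)
19 | (1S,4R,5R)-4-(trimethylsilyloxy)dauc-8-en-6-one | CC(C)[C@]1(O[Si](C)(C)C)CC[C@@]2(C)CC=C(C)CC(=O)[C@H]21 | intermediate (not isolated)
20 | (1S,4R,5R)-4-hydroxydauc-8-en-6-one | CC(C)[C@]1(O)CC[C@@]2(C)CC=C(C)CC(=O)[C@H]21 | intermediate
21 | (1S,4R,5S,6R)-dauc-8-ene-4,6-diol | CC(C)[C@]1(O)CC[C@@]2(C)CC=C(C)C[C@@H](O)[C@H]21 | intermediate
22 | 4-[(tert-butyldimethylsilyl)oxy]benzoic acid | CC(C)(C)[Si](C)(C)Oc1ccc(cc1)C(O)=O | starting material
23 | (1S,4R,5S,6R)-4-hydroxydauc-8-en-6-yl 4-[(tert-butyldimethylsilyl)oxy]benzoate | CC(C)[C@]1(O)CC[C@@]2(C)CC=C(C)C[C@@H](OC(=O)c3ccc(O[Si](C)(C)C(C)(C)C)cc3)[C@H]21 | intermediate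
24 | (1S,4R,5S,6R,8R,9S)-8,9-epoxy-4-hydroxydaucan-6-yl 4-[(tert-butyldimethylsilyl)oxy]benzoate | CC(C)[C@]1(O)CC[C@@]2(C)C[C@@H]3O[C@]3(C)C[C@@H](OC(=O)c3ccc(O[Si](C)(C)C(C)(C)C)cc3)[C@H]21 | intermediate
25 | (1S,4R,5S,6R,8R,9S)-8,9-epoxy-4-hydroxydaucan-6-yl 4-hydroxybenzoate | CC(C)[C@]1(O)CC[C@@]2(C)C[C@@H]3O[C@]3(C)C[C@@H](OC(=O)c3ccc(O)cc3)[C@H]21 | target

## Step count and least certain steps

Total: 14 steps. Longest linear sequence: 14 steps (1 to 25; 22 is purchased).

Step 5 (key step). What may go wrong: proton loss from the C1 cation outruns the shift (simple dehydration), the liberated water or fluoride intercepts the cation, or prolonged acid contact protonates the C8–C9 alkene and starts transannular cyclisation; a competing C6 shift would erode the C1 configuration. Fallback: the same cation is entered from an alkene under water-free, catalytic-acid conditions. Wittig methylenation of 9 (Ph3P=CH2, THF) would give (4S,5S)-8-methyl-1-methylidene-4-(propan-2-yl)spiro[4.5]dec-7-ene F1. A catalytic strong acid with a non-nucleophilic counter-ion (HNTf2, CH2Cl2, −78 °C) would protonate the 1,1-disubstituted alkene to the C1 cation, which can only shift or revert. This sets out from 9 and returns at 12.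

Step 1. What may go wrong: insufficient enantioselection for a branched alkyl group on the five-membered enone, or incomplete silylation of the zinc enolate. Fallback: the stereocentre is set by hydride instead of by the alkyl group. Addition of isopropylmagnesium chloride/CeCl3 to 1 would give 1-(propan-2-yl)cyclopent-2-en-1-ol F2. Oxidative transposition with [C5H5NH][CrO3Cl] would give 3-(propan-2-yl)cyclopent-2-en-1-one F3. Copper-hydride asymmetric conjugate reduction (CuCl, NaOtBu, p-Tol-BINAP of the appropriate configuration, Ph2SiH2) would give (S)-diphenyl{[3-(propan-2-yl)cyclopent-1-en-1-yl]oxy}silane F4, with the same enol regiochemistry as 4. Its Mannich reaction with dimethylmethyleneammonium iodide rejoins the route. This sets out from 1 and returns at 5.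

Step 6. What may go wrong: hydrogen abstraction from C3 instead of C6 (oxygen then ends at C5), or competing ene reaction at the C8–C9 alkene. Fallback: mCPBA (1 equiv, CH2Cl2, −40 °C) on 12 would give (1S)-4,5-epoxydauc-8-ene F5 on either face. Lithium diethylamide or diethylaluminium 2,2,6,6-tetramethylpiperidide would isomerise it by syn β-elimination toward C6. This sets out from 12 and returns at 14.

Step 10. What may go wrong: ionisation of C4–O instead of C5–O (both epoxide carbons are fully substituted) with Meinwald-type ring contraction, or enol silylation of 19 with loss of the C5 configuration. Fallback: oxidation of 17 with the periodinane 1,1,1-triacetoxy-1,1-dihydro-1,2-benziodoxol-3(1H)-one would give (1S,4R,5R)-4,5-epoxydauc-8-en-6-one F6. SmI2 (THF/MeOH, −78 °C) cleaves only the C–O bond α to the ketone, and C5 is then set by protonation toward the cis-fused isomer. This sets out from 17 and returns at 20.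

Step 13. What may go wrong: poor facial selectivity of oxygen transfer, since the C1 methyl lies on the lower face, or acid-induced attack of the C4 hydroxyl on the new epoxide. Fallback: the bromohydrin route reverses the facial outcome of direct epoxidation. NBS in aqueous THF on 23 would give (1S,4R,5S,6R,8R,9R)-9-bromo-4,8-dihydroxydaucan-6-yl 4-[(tert-butyldimethylsilyl)oxy]benzoate F7 (bromine up, C8 hydroxyl down). DBU in CH2Cl2 then closes the lower-face epoxide. This sets out from 23 and returns at 24.

## Further compounds

F1 | step 5 | (4S,5S)-8-methyl-1-methylidene-4-(propan-2-yl)spiro[4.5]dec-7-ene | CC(C)[C@@H]1CCC(=C)[C@]12CCC(C)=CC2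
F2 | step 1 | 1-(propan-2-yl)cyclopent-2-en-1-ol (racemic) | CC(C)C1(O)C=CCC1
F3 | step 1 | 3-(propan-2-yl)cyclopent-2-en-1-one | CC(C)C1=CC(=O)CC1
F4 | step 1 | (S)-diphenyl{[3-(propan-2-yl)cyclopent-1-en-1-yl]oxy}silane | O([SiH](c1ccccc1)c1ccccc1)C1=C[C@H](C(C)C)CC1
F5 | step 6 | (1S)-4,5-epoxydauc-8-ene (either epoxide face) | CC(C)C12OC13CCC(C)=CC[C@]3(C)CC2
F6 | step 10 | (1S,4R,5R)-4,5-epoxydauc-8-en-6-one | CC(C)[C@@]12O[C@@]13C(=O)CC(C)=CC[C@]3(C)CC2
F7 | step 13 | (1S,4R,5S,6R,8R,9R)-9-bromo-4,8-dihydroxydaucan-6-yl 4-[(tert-butyldimethylsilyl)oxy]benzoate | CC(C)[C@]1(O)CC[C@@]2(C)C[C@@H](Br)[C@](C)(O)C[C@@H](OC(=O)c3ccc(O[Si](C)(C)C(C)(C)C)cc3)[C@H]21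
A1 | alternative 1 | methyl (6R)-8-[(tert-butyldimethylsilyl)oxy]-2-diazo-6-methyl-3-oxooctanoate | COC(=O)C(=[N+]=[N-])C(=O)CC[C@@H](C)CCO[Si](C)(C)C(C)(C)C
A2 | alternative 1 | methyl 2-{2-[(tert-butyldimethylsilyl)oxy]ethyl}-2-methyl-5-oxocyclopentane-1-carboxylate | COC(=O)[C@H]1C(=O)CC[C@@]1(C)CCO[Si](C)(C)C(C)(C)C
A3 | alternative 2 | 3-diazo-1-[2-(2-methoxy-4-methylphenyl)-1,3-dioxolan-2-yl]butan-2-one | COc1cc(C)ccc1C1(CC(=O)C(C)=[N+]=[N-])OCCO1
A4 | alternative 2 | methoxy-substituted 8a-methyl azulenone ethylene ketal (cycloheptatriene form) | COC1=C2C3(CC(=O)[C@@]2(C)C=CC(C)=C1)OCCO3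
A5 | alternative 3 | (Z)-3-methyl-5-[(1S)-1-methyl-3-(propan-2-yl)cyclopent-2-en-1-yl]pent-3-enal oxime | CC(C)C1=C[C@](C)(C/C=C(C)\CC=NO)CC1
A6 | alternative 3 | tricyclic isoxazoline spanning C4, C5 and C6 | CC(C)[C@@]12CC[C@@]3(C)CC=C(C)CC(=NO1)[C@@H]23
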